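## Retrosynthetic overview

- **Feature:** the carbon of ring A that becomes C8a is the only unsubstituted ortho position of a 2,3,4-trimethoxybenzoyl group. It stands para to the middle methoxy group (C6-OMe of the isoflavone), so the ring-A radical cation can accept O1 at that carbon.
- **Last cuts:** the free 3'-OH comes from its pivalate. Before that, O1–C8a is opened to the Z-enol of an α-formyl deoxybenzoin (anodic C–H/O–H coupling).
- **C3–C4:** made by C-acylation of the morpholine enamine of the ring-B arylacetaldehyde with 2,3,4-trimethoxybenzoyl chloride, followed by hydrolysis.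
- **Ring-B aldehyde:** made from 2,3-dihydroxybenzaldehyde by 2-O-methylation, 3-O-pivaloylation and Wittig one-carbon homologation.
- **Ring order:** rings A and B are bought. The pyranone ring C is the only ring formed, in the penultimate step.

Key step: step 9

Remark: the target has no stereocentre, and the C3–C1' axis carries too little ortho bulk to be resolved. The compound is therefore achiral and no enantiomer has to be selected. The only geometric element of the route is the enol double bond of the electrolysis precursor.

## Route

Step 1
Reactants: 1 2,3-dihydroxybenzaldehyde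
Product: 2 3-hydroxy-2-methoxybenzaldehyde
Conditions: MeI (1.05 equiv), K2CO3 (1.0 equiv), DMF, 0 °C → rt
Reagents that add atoms: iodomethane, CI
Why: Williamson ether synthesis on the mono-phenoxide: the 2-OH is conjugated with the ortho formyl group and is the more acidic one, so one equivalent of carbonate ionises only it and MeI caps O2 while O3 stays protonated.

Step 2
Reactants: 2 3-hydroxy-2-methoxybenzaldehyde
Product: 3 3-formyl-2-methoxyphenyl pivalate
Conditions: PivCl, Et3N, DMAP (cat.), CH2Cl2, 0 °C → rt
Reagents that add atoms: pivaloyl chloride, CC(C)(C)C(=O)Cl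
Why: DMAP-catalysed O-acylation of the only remaining phenol, to which the aldehyde and the aryl methyl ether are inert.

Step 3
Reactants: 3 3-formyl-2-methoxyphenyl pivalate
Product: 4 2-methoxy-3-(2-methoxyethenyl)phenyl pivalate (E/Z mixture)
Conditions: Ph3P(CH2OMe)Cl (1.3 equiv), KOtBu (1.25 equiv), THF, 0 °C; then 3, −20 °C → rt
Reagents that add atoms: (methoxymethyl)triphenylphosphonium chloride, COC[P+](c1ccccc1)(c1ccccc1)c1ccccc1.[Cl-]
Why: Wittig olefination with the methoxymethylene ylide, pre-formed with a slight deficit of base so that no alkoxide is left to attack the hindered aryl ester; the E/Z mixture does not matter because both isomers give the same aldehyde.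

Step 4
Reactants: 4 2-methoxy-3-(2-methoxyethenyl)phenyl pivalate
Product: 5 2-methoxy-3-(2-oxoethyl)phenyl pivalate
Conditions: 3 M HCl, THF, 50 °C
Reagents that add atoms: water, O
Why: Acid-catalysed enol ether hydrolysis (C-protonation, hydration of the oxocarbenium ion, loss of methanol), to which the aryl pivalate and the aryl methyl ether are stable; the sensitive arylacetaldehyde is carried on at once.

Step 5
Reactants: 5 2-methoxy-3-(2-oxoethyl)phenyl pivalate; 6 morpholine
Product: 7 2-methoxy-3-[(E)-2-(morpholin-4-yl)ethenyl]phenyl pivalate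
Conditions: morpholine (1.05 equiv), 4 Å MS, toluene, 0 °C → rt
Reagents that add atoms: none
Why: Enamine condensation of an aldehyde with a secondary amine, driven by the sieves and by conjugation of the new C=C with ring B, which also sets the E geometry; the aldehyde takes up morpholine far faster than the hindered pivalate can.

Step 6
Reactants: 8 2,3,4-trimethoxybenzoic acid
Product: 9 2,3,4-trimethoxybenzoyl chloride
Conditions: (COCl)2, DMF (cat.), CH2Cl2, 0 °C → rt
Reagents that add atoms: oxalyl chloride, O=C(Cl)C(=O)Cl
Why: Acid chloride formation through the catalytic chloroiminium (Vilsmeier-type) species, under mild gas-evolving conditions that leave the methyl ethers untouched.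

Step 7
Reactants: 7 2-methoxy-3-[(E)-2-(morpholin-4-yl)ethenyl]phenyl pivalate; 9 2,3,4-trimethoxybenzoyl chloride
Product: 10 (E)-2-[2-methoxy-3-(pivaloyloxy)phenyl]-3-(morpholin-4-yl)-1-(2,3,4-trimethoxyphenyl)prop-2-en-1-one
Conditions: Et3N (1.5 equiv), CH2Cl2, 0 → 40 °C
Reagents that add atoms: none
Why: Stork enamine C-acylation: the β-carbon of the enamine attacks the aroyl chloride (which cannot form a ketene) and Et3N deprotonates the acyl iminium ion to the stable push–pull enaminone, forming C3–C4, while any N-acylation is reversible; the geometry of this easily rotating C=C is erased in the next step.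

Step 8
Reactants: 10 (E)-2-[2-methoxy-3-(pivaloyloxy)phenyl]-3-(morpholin-4-yl)-1-(2,3,4-trimethoxyphenyl)prop-2-en-1-one
Product: 11 (Z)-3-hydroxy-2-[2-methoxy-3-(pivaloyloxy)phenyl]-1-(2,3,4-trimethoxyphenyl)prop-2-en-1-one
Conditions: 1 M HCl, THF, rt
Reagents that add atoms: water, O
Why: Acid hydrolysis of a vinylogous amide (protonation, addition of water at the aminomethine carbon, loss of morpholine) gives the β-keto aldehyde, which settles as its hydrogen-bonded Z-enol, the thermodynamic tautomer.

Step 9
Reactants: 11 (Z)-3-hydroxy-2-[2-methoxy-3-(pivaloyloxy)phenyl]-1-(2,3,4-trimethoxyphenyl)prop-2-en-1-one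
Product: 12 2-methoxy-3-(5,6,7-trimethoxy-4-oxo-4H-chromen-3-yl)phenyl pivalate
Conditions: BDD(+)|Pt(−), undivided cell, Bu4NPF6 (0.1 M), dry HFIP (0.02 M in 11), no base, controlled potential at the foot of the first anodic wave, 2.1–2.2 F mol⁻¹, rt, N2
Reagents that add atoms: none
Why: Proposed new method: the anode removes one electron from ring A, the best donor in the molecule once ring B carries the ester and the enol is kept un-ionised (no base is added), and HFIP prolongs the life of this radical cation. The resting form of 11 is the s-cis O–H···O=C4 chelate, in which the enol oxygen faces the carbonyl oxygen and not the ring, so closure needs a half turn about C3–C4 to the s-trans rotamer of the Z-enol; HFIP, a strong hydrogen-bond donor to C4=O, loosens the chelate and makes that rotamer accessible. The enol oxygen then adds to the free ortho carbon (C8a), which lies para to the central methoxy group and shares the positive charge, and loss of the O–H proton, a second electron and the C8a proton (ECEC sequence) restores aromaticity, the two protons leaving as H2 at the cathode. The closest known reaction types are the anodic dehydrogenative lactonisation of biaryl-2-carboxylic acids and the capture of alkoxyarene radical cations by N- or O-nucleophiles para to a methoxy group, whereas an enol oxygen closing a chromone in this way is without precedent. The pyranone ring closes in a 6-endo-trig mode onto an aromatic sp2 carbon and no stereocentre is created. The step needs oxidation of ring A before ring B and the enol C=C, which is secured by the pivalate, by the ortho-methoxy twist that decouples ring B from the enol and by electrolysis at the foot of the first wave, and it needs C8a rather than the methoxy-bearing ortho carbon, which is secured because only the C8a adduct has a proton to lose and is drained by the second electron transfer while the ipso adduct can only revert; the product should be shielded from further oxidation by its now coplanar carbonyl group and by the vinylogous-ester character of O1.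

Step 10
Reactants: 12 2-methoxy-3-(5,6,7-trimethoxy-4-oxo-4H-chromen-3-yl)phenyl pivalate
Product: 13 3-(3-hydroxy-2-methoxyphenyl)-5,6,7-trimethoxy-4H-chromen-4-one (target)
Conditions: K2CO3 (1.5 equiv), MeOH, 0 °C → rt; then 1 M HCl to pH 5
Reagents that add atoms: none
Why: Base-mediated transesterification (methanolysis) of an aryl ester, whose phenoxide is a good leaving group, so carbonate at or below room temperature should be enough, and under these conditions the isoflavone pyranone is not opened at C2.

## Compound list

1 | 2,3-dihydroxybenzaldehyde | O=Cc1cccc(O)c1O | starting material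
2 | 3-hydroxy-2-methoxybenzaldehyde | COc1c(O)cccc1C=O | intermediate
3 | 3-formyl-2-methoxyphenyl pivalate | COc1c(C=O)cccc1OC(=O)C(C)(C)C | intermediate
4 | 2-methoxy-3-(2-methoxyethenyl)phenyl pivalate (E/Z mixture, geometry not defined) | COC=Cc1cccc(OC(=O)C(C)(C)C)c1OC | intermediate
5 | 2-methoxy-3-(2-oxoethyl)phenyl pivalate | O=CCc1cccc(OC(=O)C(C)(C)C)c1OC | intermediate
6 | morpholine | C1COCCN1 | starting material
7 | 2-methoxy-3-[(E)-2-(morpholin-4-yl)ethenyl]phenyl pivalate | COc1c(/C=C/N2CCOCC2)cccc1OC(=O)C(C)(C)C | intermediate
8 | 2,3,4-trimethoxybenzoic acid | COc1ccc(C(=O)O)c(OC)c1OC | starting material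
9 | 2,3,4-trimethoxybenzoyl chloride | COc1ccc(C(Cl)=O)c(OC)c1OC | intermediate
10 | (E)-2-[2-methoxy-3-(pivaloyloxy)phenyl]-3-(morpholin-4-yl)-1-(2,3,4-trimethoxyphenyl)prop-2-en-1-one | O=C(c1ccc(OC)c(OC)c1OC)/C(=C/N1CCOCC1)c1cccc(OC(=O)C(C)(C)C)c1OC | intermediate
11 | (Z)-3-hydroxy-2-[2-methoxy-3-(pivaloyloxy)phenyl]-1-(2,3,4-trimethoxyphenyl)prop-2-en-1-one | O/C=C(\C(=O)c1ccc(OC)c(OC)c1OC)c1cccc(OC(=O)C(C)(C)C)c1OC | intermediate
12 | 2-methoxy-3-(5,6,7-trimethoxy-4-oxo-4H-chromen-3-yl)phenyl pivalate | COc1cc2occ(-c3cccc(OC(=O)C(C)(C)C)c3OC)c(=O)c2c(OC)c1OC | intermediate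
13 | 3-(3-hydroxy-2-methoxyphenyl)-5,6,7-trimethoxy-4H-chromen-4-one (3'-hydroxy-2',5,6,7-tetramethoxyisoflavone) | COc1cc2occ(-c3cccc(O)c3OC)c(=O)c2c(OC)c1OC | target

## Step count

Total step count: 10.
Longest linear sequence: 9 steps (steps 1–5 and 7–10). Step 6 is the convergent branch.

## Steps most likely to fail

**1. Step 9.** Three processes may defeat it:
- Electron loss may occur from the enol/ring-B styrene unit instead of ring A, followed by radical coupling or solvent capture.
- The ipso adduct at the methoxy-bearing ortho carbon may collapse with loss of methanol.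
- The newly para-dioxygenated ring A may be oxidised further.

The fallback sets out from 5 and returns at 12, and buys O1 with a phenol instead of making the bond at the anode. Pinnick oxidation of 5 (NaClO2, NaH2PO4, 2-methyl-2-butene, t-BuOH/H2O) would give [2-methoxy-3-(pivaloyloxy)phenyl]acetic acid F1. Friedel–Crafts acylation of commercial 3,4,5-trimethoxyphenol with this acid in BF3·OEt2 at about 80 °C can only strike ortho to the phenol. It would give 2-methoxy-3-[2-(6-hydroxy-2,3,4-trimethoxyphenyl)-2-oxoethyl]phenyl pivalate F2. DMF dimethyl acetal in toluene at 90 °C would form (E)-3-(dimethylamino)-1-(6-hydroxy-2,3,4-trimethoxyphenyl)-2-[2-methoxy-3-(pivaloyloxy)phenyl]prop-2-en-1-one F3. This closes by addition–elimination of the phenol oxygen to 12, the classical deoxybenzoin isoflavone synthesis.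

**2. Step 7.** C-acylation may be slow, because a donor-rich ortho-substituted aroyl chloride meets a conjugated ortho-substituted enamine. N-acylation, enamine hydrolysis and self-condensation of the liberated aldehyde could then take over.

The fallback sets out from 3 (with 9) and returns at 11, and avoids both the arylacetaldehyde and the enamine. NaBH4 in MeOH at 0 °C would reduce 3 to 3-(hydroxymethyl)-2-methoxyphenyl pivalate F4. PBr3 in CH2Cl2 would give 3-(bromomethyl)-2-methoxyphenyl pivalate F5. Zinc dust with LiCl in THF would insert to give [2-methoxy-3-(pivaloyloxy)benzyl]zinc bromide F6, which tolerates the ester. Pd(PPh3)4-catalysed Negishi-type acylation with 9 would give 2-methoxy-3-[2-oxo-2-(2,3,4-trimethoxyphenyl)ethyl]phenyl pivalate F7. Condensation with DMF dimethyl acetal (neat, 100 °C) would give (E)-3-(dimethylamino)-2-[2-methoxy-3-(pivaloyloxy)phenyl]-1-(2,3,4-trimethoxyphenyl)prop-2-en-1-one F8, which is hydrolysed as in step 8 to 11.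

**3. Step 1.** Discrimination between O2 and O3 in the hydrogen-bonded mono-anion may be poor, and double methylation may occur.

The fallback sets out from 1 and returns at 2, and blocks O3 first. NaH (2.2 equiv) in DMSO/THF forms the dianion, whose non-conjugated 3-oxide is the more nucleophilic. BnBr (1 equiv) would give 3-(benzyloxy)-2-hydroxybenzaldehyde F9. MeI/K2CO3 in DMF would give 3-(benzyloxy)-2-methoxybenzaldehyde F10. Hydrogenolysis (H2 1 atm, Pd/C, EtOAc, stopped after one equivalent) would free 2.

## Further compounds

F1 | step 9 | [2-methoxy-3-(pivaloyloxy)phenyl]acetic acid | COc1c(CC(=O)O)cccc1OC(=O)C(C)(C)C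
F2 | step 9 | 2-methoxy-3-[2-(6-hydroxy-2,3,4-trimethoxyphenyl)-2-oxoethyl]phenyl pivalate | COc1cc(O)c(C(=O)Cc2cccc(OC(=O)C(C)(C)C)c2OC)c(OC)c1OC
F3 | step 9 | (E)-3-(dimethylamino)-1-(6-hydroxy-2,3,4-trimethoxyphenyl)-2-[2-methoxy-3-(pivaloyloxy)phenyl]prop-2-en-1-one | CN(C)/C=C(/C(=O)c1c(O)cc(OC)c(OC)c1OC)c1cccc(OC(=O)C(C)(C)C)c1OC
F4 | step 7 | 3-(hydroxymethyl)-2-methoxyphenyl pivalate | COc1c(CO)cccc1OC(=O)C(C)(C)C
F5 | step 7 | 3-(bromomethyl)-2-methoxyphenyl pivalate | COc1c(CBr)cccc1OC(=O)C(C)(C)C
F6 | step 7 | [2-methoxy-3-(pivaloyloxy)benzyl]zinc bromide | COc1c(C[Zn]Br)cccc1OC(=O)C(C)(C)C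
F7 | step 7 | 2-methoxy-3-[2-oxo-2-(2,3,4-trimethoxyphenyl)ethyl]phenyl pivalate | COc1ccc(C(=O)Cc2cccc(OC(=O)C(C)(C)C)c2OC)c(OC)c1OC
F8 | step 7 | (E)-3-(dimethylamino)-2-[2-methoxy-3-(pivaloyloxy)phenyl]-1-(2,3,4-trimethoxyphenyl)prop-2-en-1-one | CN(C)/C=C(/C(=O)c1ccc(OC)c(OC)c1OC)c1cccc(OC(=O)C(C)(C)C)c1OC
F9 | step 1 | 3-(benzyloxy)-2-hydroxybenzaldehyde | O=Cc1cccc(OCc2ccccc2)c1O
F10 | step 1 | 3-(benzyloxy)-2-methoxybenzaldehyde | COc1c(C=O)cccc1OCc1ccccc1
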